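All runs were generated by integration from invented constants, noise included.

The delta run, with 3 equiv of G, had 2.4% of its J left at 40.0 h, and the alpha run, with 0.79 equiv, had 27.5%, which is more.

| flask | J | G | remark | time |
|---|---|---|---|---|
| alpha | 0.10 M | 0.79 equiv | run made earlier |  |
| delta | 0.10 M | 3 equiv | run made earlier |  |
| winter | 0.10 M | 1.00 equiv |  | 40 h |
| summer | 0.10 M | 2.00 equiv |  | 40 h |
| dusk | 0.10 M | 4.00 equiv |  | 40 h |

| run | time / h | J / % | Z / % |
|---|---|---|---|
| alpha | 5.00 | 78.2 | 10.1 |
| alpha | 15.0 | 53.0 | 17.0 |
| alpha | 25.0 | 39.4 | 17.0 |
| alpha | 40.0 | 27.5 | 16.6 |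
| delta | 5.00 | 50.4 | 33.4 |
| delta | 15.0 | 16.5 | 42.2 |
| delta | 25.0 | 8.2 | 39.6 |
| delta | 40.0 | 2.4 | 33.6 |

(each reading ± 0.5 percentage points)

* part of the J that has reacted at the end, winter
* part of the J that has reacted at the end, summer
* part of the J that has reacted at the end, dusk
* what raising the equivalents of G from its lowest to its highest value here does to the part of the J that has reacted (changes below 5 percentage points count as none) (it rises / no change / it falls)

- the numbers in the tables scatter by 0.5 percentage points (one standard deviation)

We put both runs on one scale, Λ = ln(J charged / J left), the ordinate of a pseudo-first-order plot. Now we turn the question round. For G to make no difference, the two runs would have to stand at the same Λ, so a zero slope against equivalents is the zero of our scale, and for conversion to fall the slope would have to be negative. The readings at the final time give: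

Λ(alpha) = 1.29, Λ(delta) = 3.73

s = (Λ(delta) − Λ(alpha)) / (difference in equivalents) = 1.10

We call s, the gain in Λ per equivalent of G at a fixed time, as read off these two scattered runs, the survival slope. Our own reckoning assumes a straight line in equivalents, and dusk lies beyond both runs:

winter 78.2%, summer 92.8%, dusk 99.2% reacted

With winter held at our figure, a change under 5 percentage points from winter to dusk would need s below 0.0868, and s is larger than that by a factor of 12.7.

The forecast says 78.5%, 93% and 99.4%, slightly higher than ours, and it rises: “Conversion therefore rises with G, levelling off near completion”.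

The flasks give 77.1%, 92.1% and 99.3%; from winter to dusk conversion changes thus: it rises, by 22 points.

    J + G → D + Z (k = 0.429 M⁻¹ h⁻¹)
    G + D ⇌ Q, settled at all times (K = 6190 M⁻¹)
    2 J → X (k = 0.109 M⁻¹ h⁻¹)
    G + Z → L (k = 0.125 M⁻¹ h⁻¹)
    J + Z → E (k = 0.512 M⁻¹ h⁻¹)

Between winter and dusk the Λ of the flasks climbs by 1.16 per equivalent, against our s of 1.10. In dusk, J + G had half of its turnover up to 40.0 h behind it by 3.71 h and J + Z by 6.94 h. In dusk, G + Z had 22% of its turnover up to that time behind it at 8.00 h and ran on, with L at 43.7% and Z at 27.8% of the J charged at 40.0 h. The slope read from alpha and delta at 25.0 h is 0.710, which, carried on from the delta reading, puts J in dusk read at 25 h at 4.03%; that flask holds 3.28%.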